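Readings and results are calculated for substances that don't exist, and the scatter is random.

Start from the substrate.

the same everywhere: substrate 0.050 M; gas phase 15 mM (held)
- Friday's: free catalyst 0.20 mM; run made earlier
- Sunday's: free catalyst 0.38 mM; run made earlier
- ash: free catalyst 0.17 mM; time 2.0 h
- elm: free catalyst 0.34 mM; time 2.0 h

| run | time / min | target / % | isomer of the product / % | side product / % | substrate / % |
|---|---|---|---|---|---|
| Friday's | 20.0 | 0 | 0 | 1 | 95 |
| Friday's | 40.0 | 4 | 2 | 4 | 89 |
| Friday's | 60.0 | 10 | 1 | 9 | 81 |
| Friday's | 80.0 | 9 | 6 | 14 | 70 |
| Sunday's | 20.0 | 5 | 1 | 1 | 94 |
| Sunday's | 40.0 | 10 | 0 | 6 | 85 |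
| Sunday's | 60.0 | 14 | 4 | 13 | 70 |
| Sunday's | 80.0 | 17 | 8 | 18 | 62 |

(scatter of a reading: 1.5 percentage points)

* which of these there is most of at the end, counted by the substrate in it, ash (target / isomer of the product / substrate / side product)
* which of these there is most of at the end, counted by the substrate in it, elm (target / isomer of the product / substrate / side product)
* the largest of these amounts at the end, in percent of the substrate charged, ash
* the largest of these amounts at the end, in percent of the substrate charged, elm

- a species is counted by the substrate in it: one side product counts as two
- at the start none of the gas phase is in solution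

In both runs the substrate falls slowly at first, then steadily. So solve each end and join them. At the late end, within the scatter, I take the logarithm of the substrate left as a straight line. Between 40.0 min and 80.0 min, its slope is 0.00600 min⁻¹ in Friday's run and 0.00789 min⁻¹ in Sunday's. At the early end, those lines run back to zero loss near 20.0 min, which I take as the lag. Between the two runs, the slope goes with free catalyst to the power 0.425.

Now fold these into one number. For elm I get 0.752, starting from Sunday's run. This is the burn number: the slope, scaled by that power to the flask's free catalyst, times the time past the lag. I take the substrate left as e to the minus burn number, so I reckon that elm keeps 47.1%. Ash, from Friday's run, has 0.560, and I reckon that it keeps 57.1%.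

Is one number enough? No. It says what is left, not what leads. You need a second number, the biggest share of the reacted substrate read in a product at the last readings of the two runs. That is side product in Friday's last reading, 0.483. With that share held, substrate leads while the burn number stays below 1.12. Elm stands below it, and ash lower still. So I say substrate in both.

The forecast also names substrate for ash and substrate for elm. It gives 56% for ash (48% to 63%) and 46% for elm (37% to 54%), scaling by the square root of catalyst. Its words: “Substrate therefore remains the largest in both runs”. My figures, 57.1% for ash and 47.1% for elm, lie above its figures.

After 2.0 h, ash holds 58.1% of substrate and elm holds 43.7% of substrate.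

    target ⇌ isomer of the product (K = 0.690, k = 2.70 × 10⁻⁴ s⁻¹)
    gas phase ⇌ dissolved gas, rate k2*(csat - [dissolved gas]) (kL = 4.30 × 10⁻⁴ s⁻¹)
    free catalyst + target → spent catalyst (k = 0.00800 M⁻¹ s⁻¹)
    substrate + target → side product (k = 0.00650 M⁻¹ s⁻¹)
    substrate + dissolved gas + free catalyst → free catalyst + target (k = 48.0 M⁻² s⁻¹)

Now leave elm until 8.0 h. The time past the lag stretches, so the burn number becomes 3.46, above 1.12. The reckoning leaves 3.14% of substrate and puts side product in front, at 46.8% by the share. That flask holds 2.35% of substrate, and side product leads at 64.3%.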